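The target is disconnected at the three bonds around C4 of the all-cis (2R,3R,4R) unit: C4–O(bridge), C3–C4 and O1–C2. C4, which carries the ether oxygen and sits ortho to O1 on ring A, is an aldehyde carbon, and its neighbours C3 (oxygen) and C2 (aryl) are a cis-enol ester. One three-component oxa-Diels–Alder reaction of a 4-alkoxy ortho-quinone methide therefore closes the pyran ring of this unit, sets C2, C3 and C4 and forges the 4-O-4' ether. Its precursors are a salicylaldehyde, a Z-enol benzoate and the enantiopure, benzyl-protected 2,3-trans-3,4-cis flavan-4-ol (primed unit).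

Key step: step 11

Remark: flavan numbering is used, unprimed for the all-cis unit and primed for the 2,3-trans unit; the sense of induction of (S)-t-BuPyOx in step 6 is assumed by analogy with simple chromones, and the mirror-image ligand is taken if it proves opposite.

Step 1
Reactants: 1 2,3,4-trihydroxybenzaldehyde
Product: 2 3,4-bis(benzyloxy)-2-hydroxybenzaldehyde
Conditions: BnBr (2.1 equiv), K2CO3 (2.2 equiv), DMF, rt
Reagents that add atoms: benzyl bromide, BrCc1ccccc1
Why: Williamson ether synthesis; the 2-hydroxyl is held in a hydrogen bond to the formyl group and is the least nucleophilic, so two equivalents of benzyl bromide should alkylate O3 and O4 and leave O2 free.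

Step 2
Reactants: 3 4-(benzyloxy)benzaldehyde
Product: 4 1-(benzyloxy)-4-ethynylbenzene
Conditions: dimethyl (1-diazo-2-oxopropyl)phosphonate, K2CO3, MeOH, rt
Reagents that add atoms: dimethyl (1-diazo-2-oxopropyl)phosphonate, CC(=O)C(=[N+]=[N-])P(=O)(OC)OC
Why: Seyferth–Gilbert homologation in its Ohira–Bestmann form; methanolysis of the reagent gives the diazomethylphosphonate anion, which adds to the aldehyde and, after loss of phosphate and N2, rearranges to the terminal alkyne without touching the benzyl ether.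

Step 3
Reactants: 4 1-(benzyloxy)-4-ethynylbenzene; 5 benzoic acid
Product: 6 (Z)-2-[4-(benzyloxy)phenyl]ethenyl benzoate
Conditions: [Ru(p-cymene)Cl2]2 (1 mol %), P(4-ClC6H4)3 (3 mol %), DMAP (4 mol %), toluene, 60 °C
Reagents that add atoms: none
Why: Anti-Markovnikov hydro-acyloxylation of a terminal alkyne; at the [Ru(p-cymene)Cl2]2/P(4-ClC6H4)3 catalyst the alkyne reacts through a vinylidene, benzoate adds to the metal-bound carbon and protonolysis should release the Z enol ester, the geometry on which the C2/C3 relation of the all-cis unit depends (any E isomer is removed by chromatography).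

Step 4
Reactants: 7 2,3,4-trihydroxyacetophenone
Product: 8 1-[3,4-bis(benzyloxy)-2-hydroxyphenyl]ethanone
Conditions: BnBr (2.1 equiv), K2CO3 (2.2 equiv), acetone, reflux
Reagents that add atoms: benzyl bromide, BrCc1ccccc1
Why: Williamson ether synthesis; as in step 1 the chelated 2-hydroxyl next to the carbonyl group should stay free while O3 and O4 are benzylated.

Step 5
Reactants: 8 1-[3,4-bis(benzyloxy)-2-hydroxyphenyl]ethanone
Product: 10 7,8-bis(benzyloxy)-4H-chromen-4-one, via enaminone 9 (not isolated)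
Conditions: Me2NCH(OMe)2, toluene, 100 °C; then conc. HCl, CH2Cl2, rt
Reagents that add atoms: N,N-dimethylformamide dimethyl acetal, COC(OC)N(C)C
Why: Standard chromone synthesis; condensation of the methyl ketone with the amide acetal gives the enaminone, and acid then promotes conjugate addition of the phenol and loss of dimethylamine.

Step 6
Reactants: 10 7,8-bis(benzyloxy)-4H-chromen-4-one; 11 [4-(benzyloxy)phenyl]boronic acid
Product: 12 (2R)-7,8-bis(benzyloxy)-2-[4-(benzyloxy)phenyl]chroman-4-one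
Conditions: Pd(OCOCF3)2 (5 mol %), (S)-t-BuPyOx (6 mol %), NH4PF6 (30 mol %), H2O (5 equiv), ClCH2CH2Cl, 60 °C
Reagents that add atoms: none
Why: Asymmetric conjugate addition of an arylboronic acid to a chromone (Hayashi–Miyaura-type 1,4-addition with a cationic divalent-palladium pyridine-oxazoline catalyst); transmetalation, enantiofacial insertion of C2=C3 and protonolysis of the enolate set C2 (R) under control of the ligand.

Step 7
Reactants: 12 (2R)-7,8-bis(benzyloxy)-2-[4-(benzyloxy)phenyl]chroman-4-one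
Product: 13 (2R,4R)-7,8-bis(benzyloxy)-2-[4-(benzyloxy)phenyl]chroman-4-ol
Conditions: NaBH4, MeOH/THF, 0 °C
Reagents that add atoms: none
Why: Hydride 1,2-reduction of the ketone; axial delivery should give the 2,4-cis alcohol, but the configuration at C4 is of no consequence because this centre is removed in step 8.

Step 8
Reactants: 13 (2R,4R)-7,8-bis(benzyloxy)-2-[4-(benzyloxy)phenyl]chroman-4-ol
Product: 14 (2R)-7,8-bis(benzyloxy)-2-[4-(benzyloxy)phenyl]-2H-chromene
Conditions: methyl N-(triethylammoniosulfonyl)carbamate (Burgess reagent), THF, 50 °C, dark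
Reagents that add atoms: none
Why: Burgess dehydration; the sulfamate ester of the benzylic alcohol eliminates readily because the 7-benzyloxy group assists ionisation at C4, and the neutral medium and exclusion of light keep the C2–O1 bond closed, so the C2 configuration is kept.

Step 9
Reactants: 14 (2R)-7,8-bis(benzyloxy)-2-[4-(benzyloxy)phenyl]-2H-chromene
Product: 15 (2S,3R,4R)-7,8-bis(benzyloxy)-2-[4-(benzyloxy)phenyl]chromane-3,4-diol
Conditions: OsO4 (2 mol %), NMO, acetone/H2O, 0 °C → rt
Reagents that add atoms: N-methylmorpholine N-oxide, C[N+]1([O-])CCOCC1; water, O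
Why: Catalytic syn-dihydroxylation with OsO4/NMO; the [3+2] addition takes place on the face of C3=C4 opposite to the C2 aryl group, which sets C3 (R) and C4 (R) by substrate control and gives the 2,3-trans-3,4-cis diol.

Step 10
Reactants: 15 (2S,3R,4R)-7,8-bis(benzyloxy)-2-[4-(benzyloxy)phenyl]chromane-3,4-diol
Product: 17 (2S,3R,4R)-3,7,8-tris(benzyloxy)-2-[4-(benzyloxy)phenyl]chroman-4-ol, via stannylene acetal 16 (not isolated)
Conditions: Bu2SnO, toluene, reflux (−H2O); then BnBr, CsF, DMF, rt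
Reagents that add atoms: benzyl bromide, BrCc1ccccc1
Why: Regioselective alkylation through a dibutylstannylene acetal; in a cis-1,2-diol on a six-membered ring the equatorial oxygen (O3, trans to the C2 aryl) is the nucleophilic one, so fluoride-assisted benzylation should occur at O3 and leave the pseudo-axial benzylic 4-hydroxyl free, with no stereocentre touched.

Step 11
Reactants: 2 3,4-bis(benzyloxy)-2-hydroxybenzaldehyde; 17 (2S,3R,4R)-3,7,8-tris(benzyloxy)-2-[4-(benzyloxy)phenyl]chroman-4-ol; 6 (Z)-2-[4-(benzyloxy)phenyl]ethenyl benzoate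
Product: 21 (2R,3R,4R)-7,8-bis(benzyloxy)-2-[4-(benzyloxy)phenyl]-4-{[(2S,3R,4R)-3,7,8-tris(benzyloxy)-2-[4-(benzyloxy)phenyl]chroman-4-yl]oxy}chroman-3-yl benzoate, via trimethylsilyl ether 18 (not isolated), via silylated aldehyde 19 (not isolated), via ortho-quinone methide 20 (not isolated)
Conditions: (Me3Si)2NH (1.5 equiv), Me3SiOTf (1 mol %), CH2Cl2, rt, then evaporation; 6 (2 equiv), Me3SiOTf (0.3 equiv), 2,6-di-tert-butyl-4-methylpyridine (0.1 equiv), CH2Cl2, −78 → −40 °C; Et3N quench
Reagents that add atoms: none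
Why: Me3SiOTf condenses silyl ether 18 with the aldehyde carbon of 19 to an O-flavanyl oxocarbenium ion, which loses Me3Si from the ortho oxygen to give the neutral (E)-4-alkoxy ortho-quinone methide 20, regenerating Me3SiOTf and releasing only (Me3Si)2O. The closest known reaction type is the Lewis-acid three-component coupling of salicylaldehydes, alkoxy donors and styrenes or enol derivatives to 2,4-cis-4-alkoxychromans (inverse-demand oxa-Diels–Alder reaction of 4-alkoxy ortho-quinone methides), here extended to an enol ester and a chiral secondary alkoxy group. The pyran ring of the unprimed unit closes by this intermolecular [4+2] cycloaddition, C3–C4 forming ahead of O1–C2, and the regiochemistry follows from the 4-benzyloxyphenyl group, which stabilises positive charge at C2 far better than the benzoyloxy group would at C3. The C2/C3 cis relation is copied suprafacially from the Z double bond of 6, and C4 becomes cis to both because the alkoxy group lies outside in the E quinone methide while aryl and benzoate approach endo. The absolute sense (4R, hence 2R,3R) has to come from the (4'R)-flavanyl group on the methide oxygen, whose 3'-benzyloxy arm should shield one face; adducts from the other face are diastereomers of 21 and are removed by chromatography, so the enantiopurity of 21 rests on 17 alone. The step needs the C4'–O bond to stay un-ionised and the Z geometry to survive, which the low temperature, the substoichiometric Lewis acid, the hindered pyridine base and the fast collapse to the neutral quinone methide are meant to secure.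

Step 12
Reactants: 21 the benzoate of step 11
Product: 22 (2R,3R,4R)-7,8-bis(benzyloxy)-2-[4-(benzyloxy)phenyl]-4-{[(2S,3R,4R)-3,7,8-tris(benzyloxy)-2-[4-(benzyloxy)phenyl]chroman-4-yl]oxy}chroman-3-ol
Conditions: K2CO3 (0.3 equiv), MeOH/THF, rt
Reagents that add atoms: none
Why: Base-catalysed transesterification (methanolysis) of the secondary benzoate; benzyl ethers and the bridging ether are inert to methoxide, the phenols are still masked, and no centre is epimerisable.

Step 13
Reactants: 22 the heptabenzyl ether alcohol of step 12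
Product: 23 (2R,3R,4R)-4-{[(2S,3R,4R)-3,7,8-trihydroxy-2-(4-hydroxyphenyl)chroman-4-yl]oxy}-2-(4-hydroxyphenyl)chromane-3,7,8-triol (CNP0241481.1)
Conditions: H2 (1 atm), Pd(OH)2/C, THF/MeOH, rt
Reagents that add atoms: none
Why: Catalytic hydrogenolysis of the seven benzyl ethers on non-acidic Pd(OH)2/C in a neutral solvent; the primary O–CH2Ph bonds should cleave much faster than the hindered secondary cyclic benzylic C–O bonds (C2–O1, C2'–O1', C4–O–C4'), and the reaction is stopped as soon as debenzylation is complete.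

Compound list
1 | 2,3,4-trihydroxybenzaldehyde | O=Cc1ccc(O)c(O)c1O | starting material
2 | 3,4-bis(benzyloxy)-2-hydroxybenzaldehyde | O=Cc1ccc(OCc2ccccc2)c(OCc2ccccc2)c1O | intermediate
3 | 4-(benzyloxy)benzaldehyde | O=Cc1ccc(OCc2ccccc2)cc1 | starting material
4 | 1-(benzyloxy)-4-ethynylbenzene | C#Cc1ccc(OCc2ccccc2)cc1 | intermediate
5 | benzoic acid | OC(=O)c1ccccc1 | starting material
6 | (Z)-2-[4-(benzyloxy)phenyl]ethenyl benzoate | O=C(O/C=C\c1ccc(OCc2ccccc2)cc1)c1ccccc1 | intermediate
7 | 2,3,4-trihydroxyacetophenone | CC(=O)c1ccc(O)c(O)c1O | starting material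
8 | 1-[3,4-bis(benzyloxy)-2-hydroxyphenyl]ethanone | CC(=O)c1ccc(OCc2ccccc2)c(OCc2ccccc2)c1O | intermediate
9 | (E)-1-[3,4-bis(benzyloxy)-2-hydroxyphenyl]-3-(dimethylamino)prop-2-en-1-one (enaminone) | CN(C)/C=C/C(=O)c1ccc(OCc2ccccc2)c(OCc2ccccc2)c1O | intermediate
10 | 7,8-bis(benzyloxy)-4H-chromen-4-one | O=c1ccoc2c(OCc3ccccc3)c(OCc3ccccc3)ccc12 | intermediate
11 | [4-(benzyloxy)phenyl]boronic acid | OB(O)c1ccc(OCc2ccccc2)cc1 | starting material
12 | (2R)-7,8-bis(benzyloxy)-2-[4-(benzyloxy)phenyl]chroman-4-one | O=C1C[C@H](c2ccc(OCc3ccccc3)cc2)Oc2c1ccc(OCc1ccccc1)c2OCc1ccccc1 | intermediate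
13 | (2R,4R)-7,8-bis(benzyloxy)-2-[4-(benzyloxy)phenyl]chroman-4-ol (2,4-cis) | O[C@@H]1C[C@H](c2ccc(OCc3ccccc3)cc2)Oc2c1ccc(OCc1ccccc1)c2OCc1ccccc1 | intermediate
14 | (2R)-7,8-bis(benzyloxy)-2-[4-(benzyloxy)phenyl]-2H-chromene | C1=C[C@H](c2ccc(OCc3ccccc3)cc2)Oc2c1ccc(OCc1ccccc1)c2OCc1ccccc1 | intermediate
15 | (2S,3R,4R)-7,8-bis(benzyloxy)-2-[4-(benzyloxy)phenyl]chromane-3,4-diol (2,3-trans-3,4-cis) | O[C@@H]1c2ccc(OCc3ccccc3)c(OCc3ccccc3)c2O[C@@H](c2ccc(OCc3ccccc3)cc2)[C@@H]1O | intermediate
16 | 2,2-dibutyl-1,3,2-dioxastannolane (stannylene acetal) of diol 15 across O3 and O4 | CCCC[Sn]1(CCCC)O[C@@H]2c3ccc(OCc4ccccc4)c(OCc4ccccc4)c3O[C@@H](c3ccc(OCc4ccccc4)cc3)[C@@H]2O1 | intermediate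
17 | (2S,3R,4R)-3,7,8-tris(benzyloxy)-2-[4-(benzyloxy)phenyl]chroman-4-ol | O[C@@H]1c2ccc(OCc3ccccc3)c(OCc3ccccc3)c2O[C@@H](c2ccc(OCc3ccccc3)cc2)[C@@H]1OCc1ccccc1 | intermediate
18 | 4-O-trimethylsilyl ether of 17 | C[Si](C)(C)O[C@@H]1c2ccc(OCc3ccccc3)c(OCc3ccccc3)c2O[C@@H](c2ccc(OCc3ccccc3)cc2)[C@@H]1OCc1ccccc1 | intermediate
19 | 3,4-bis(benzyloxy)-2-(trimethylsilyloxy)benzaldehyde | O=Cc1ccc(OCc2ccccc2)c(OCc2ccccc2)c1O[Si](C)(C)C | intermediate
20 | (6E)-2,3-bis(benzyloxy)-6-({[(2S,3R,4R)-3,7,8-tris(benzyloxy)-2-[4-(benzyloxy)phenyl]chroman-4-yl]oxy}methylidene)cyclohexa-2,4-dien-1-one (4-alkoxy ortho-quinone methide) | O=C1C(OCc2ccccc2)=C(OCc2ccccc2)C=C/C1=C\O[C@@H]1c2ccc(OCc3ccccc3)c(OCc3ccccc3)c2O[C@@H](c2ccc(OCc3ccccc3)cc2)[C@@H]1OCc1ccccc1 | intermediate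
21 | (2R,3R,4R)-7,8-bis(benzyloxy)-2-[4-(benzyloxy)phenyl]-4-{[(2S,3R,4R)-3,7,8-tris(benzyloxy)-2-[4-(benzyloxy)phenyl]chroman-4-yl]oxy}chroman-3-yl benzoate | c5ccccc5COc1ccc([C@H]2Oc3c(ccc(OCc5ccccc5)c3OCc5ccccc5)[C@@H](O[C@@H]3c4ccc(OCc5ccccc5)c(OCc5ccccc5)c4O[C@@H](c4ccc(OCc5ccccc5)cc4)[C@@H]3OCc5ccccc5)[C@H]2OC(=O)c5ccccc5)cc1 | intermediate
22 | (2R,3R,4R)-7,8-bis(benzyloxy)-2-[4-(benzyloxy)phenyl]-4-{[(2S,3R,4R)-3,7,8-tris(benzyloxy)-2-[4-(benzyloxy)phenyl]chroman-4-yl]oxy}chroman-3-ol | c5ccccc5COc1ccc([C@H]2Oc3c(ccc(OCc5ccccc5)c3OCc5ccccc5)[C@@H](O[C@@H]3c4ccc(OCc5ccccc5)c(OCc5ccccc5)c4O[C@@H](c4ccc(OCc5ccccc5)cc4)[C@@H]3OCc5ccccc5)[C@H]2O)cc1 | intermediate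
23 | (2R,3R,4R)-4-{[(2S,3R,4R)-3,7,8-trihydroxy-2-(4-hydroxyphenyl)chroman-4-yl]oxy}-2-(4-hydroxyphenyl)chromane-3,7,8-triol | Oc1ccc([C@H]2Oc3c(ccc(O)c3O)[C@@H](O[C@@H]3c4ccc(O)c(O)c4O[C@@H](c4ccc(O)cc4)[C@@H]3O)[C@H]2O)cc1 | target

Total step count: 13. Longest linear sequence: 10 steps (steps 4 to 13).

Steps most likely to fail

Step 11. The facial bias exerted by the flavanyl group may be small or of the wrong sense, the dienophile may approach exo, the Z geometry may be lost if the addition runs stepwise through a long-lived benzylic cation (with benzoate participation), or the C4'–O and C4–O bonds may ionise under the Lewis acid. The fallback builds the ether by substrate-controlled steps instead of a cycloaddition. It sets out from chromone 10 and boronic acid 11, which with the mirror-image ligand (R)-t-BuPyOx under the conditions of step 6 give (2S)-7,8-bis(benzyloxy)-2-[4-(benzyloxy)phenyl]chroman-4-one F1. NaBH4 reduction as in step 7 gives (2S,4S)-7,8-bis(benzyloxy)-2-[4-(benzyloxy)phenyl]chroman-4-ol F2, and Burgess dehydration as in step 8 gives (2S)-7,8-bis(benzyloxy)-2-[4-(benzyloxy)phenyl]-2H-chromene F3. Dimethyldioxirane in acetone/CH2Cl2 at low temperature epoxidises F3 on the face opposite the aryl group to the labile 2,3-trans-3,4-epoxyflavan F4. Alcohol 17 opens F4 at the benzylic C4 with inversion (ZnCl2, THF, −78 °C → rt, in the manner of an epoxide alcoholysis used for glycal epoxides) to give the 2,3-trans-3,4-trans (2R,3S,4R) ether alcohol F5, in which the C2 aryl and the C4 alkoxy group are cis. Dess–Martin periodinane (NaHCO3, CH2Cl2) oxidises F5 to the (2R,4R) flavan-3-one F6. LiBH(s-Bu)3 in THF at −78 °C delivers hydride to the face opposite both flanking groups, so the new 3-hydroxyl should be cis to them; the product is compound 22, where the route is rejoined before step 13.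

Step 13. The bridging bis-benzylic ether may be cleaved reductively on prolonged exposure (the secondary 3'-O-benzyl group is the slowest to leave), and once the phenols are free the C4 and C4' positions may ionise on the catalyst or during isolation. The fallback sets out from 22 and traps the phenols as they are unveiled: hydrogenolysis over Pd(OH)2/C in EtOAc containing Ac2O and NaOAc should give the hexa-O-acetyl derivative with free 3- and 3'-hydroxyls F7, whose electron-poor rings no longer support ionisation and which can be purified on silica. Neutral deacetylation of the six aryl acetates with NH4OAc in aqueous MeOH under argon then gives 23.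

Step 10. The stannylene acetal may be alkylated at O4, or twice. The fallback sets out from diol 15 and tells the two hydroxyls apart by oxidation level. Activated MnO2 in CH2Cl2 oxidises only the benzylic 4-hydroxyl to (2S,3S)-7,8-bis(benzyloxy)-2-[4-(benzyloxy)phenyl]-3-hydroxychroman-4-one F8. The remaining 3-hydroxyl is benzylated without base (benzyl 2,2,2-trichloroacetimidate, catalytic TfOH, CH2Cl2/cyclohexane, rt) to (2S,3S)-3,7,8-tris(benzyloxy)-2-[4-(benzyloxy)phenyl]chroman-4-one F9. LiBH(s-Bu)3 in THF at −78 °C, attacking from the equatorial direction, should return the pseudo-axial 4-alcohol cis to the 3-benzyloxy group, which is compound 17, where the route is rejoined.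

Further compounds
F1 | step 11 | (2S)-7,8-bis(benzyloxy)-2-[4-(benzyloxy)phenyl]chroman-4-one | O=C1C[C@@H](c2ccc(OCc3ccccc3)cc2)Oc2c1ccc(OCc1ccccc1)c2OCc1ccccc1
F2 | step 11 | (2S,4S)-7,8-bis(benzyloxy)-2-[4-(benzyloxy)phenyl]chroman-4-ol | O[C@H]1C[C@@H](c2ccc(OCc3ccccc3)cc2)Oc2c1ccc(OCc1ccccc1)c2OCc1ccccc1
F3 | step 11 | (2S)-7,8-bis(benzyloxy)-2-[4-(benzyloxy)phenyl]-2H-chromene | C1=C[C@@H](c2ccc(OCc3ccccc3)cc2)Oc2c1ccc(OCc1ccccc1)c2OCc1ccccc1
F4 | step 11 | 2,3-trans-3,4-epoxyflavan from F3 (oxirane opposite the 2-aryl group) | c1ccccc1COc1ccc(cc1)[C@H]1Oc2c(OCc3ccccc3)c(OCc3ccccc3)ccc2[C@@H]2O[C@H]12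
F5 | step 11 | (2R,3S,4R)-7,8-bis(benzyloxy)-2-[4-(benzyloxy)phenyl]-4-{[(2S,3R,4R)-3,7,8-tris(benzyloxy)-2-[4-(benzyloxy)phenyl]chroman-4-yl]oxy}chroman-3-ol | c5ccccc5COc1ccc([C@H]2Oc3c(ccc(OCc5ccccc5)c3OCc5ccccc5)[C@@H](O[C@@H]3c4ccc(OCc5ccccc5)c(OCc5ccccc5)c4O[C@@H](c4ccc(OCc5ccccc5)cc4)[C@@H]3OCc5ccccc5)[C@@H]2O)cc1
F6 | step 11 | (2R,4R)-7,8-bis(benzyloxy)-2-[4-(benzyloxy)phenyl]-4-{[(2S,3R,4R)-3,7,8-tris(benzyloxy)-2-[4-(benzyloxy)phenyl]chroman-4-yl]oxy}chroman-3-one | c5ccccc5COc1ccc([C@H]2Oc3c(ccc(OCc5ccccc5)c3OCc5ccccc5)[C@@H](O[C@@H]3c4ccc(OCc5ccccc5)c(OCc5ccccc5)c4O[C@@H](c4ccc(OCc5ccccc5)cc4)[C@@H]3OCc5ccccc5)C2=O)cc1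
F7 | step 13 | hexa-O-acetate of 23 at the six phenolic oxygens (3- and 3'-hydroxyls free) | CC(=O)Oc1ccc([C@H]2Oc3c(ccc(OC(C)=O)c3OC(C)=O)[C@@H](O[C@@H]3c4ccc(OC(C)=O)c(OC(C)=O)c4O[C@@H](c4ccc(OC(C)=O)cc4)[C@@H]3O)[C@H]2O)cc1
F8 | step 10 | (2S,3S)-7,8-bis(benzyloxy)-2-[4-(benzyloxy)phenyl]-3-hydroxychroman-4-one | O=C1c2ccc(OCc3ccccc3)c(OCc3ccccc3)c2O[C@@H](c2ccc(OCc3ccccc3)cc2)[C@@H]1O
F9 | step 10 | (2S,3S)-3,7,8-tris(benzyloxy)-2-[4-(benzyloxy)phenyl]chroman-4-one | O=C1c2ccc(OCc3ccccc3)c(OCc3ccccc3)c2O[C@@H](c2ccc(OCc3ccccc3)cc2)[C@@H]1OCc1ccccc1
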